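**Plan**

Ring atoms: C1 (olefinic carbon bearing the tetraene), C2 (olefinic CH), C3 (quaternary), C4 (carbinol), C5, C6 (allylic CH2), the same in both rings.
Retrosynthesis: both C4 carbinols go back to ketones with a removable ester on C5; then, in both rings at once, the C5–C6 bond and the C1–diene bond are cut, giving two molecules of an acyclic α-allenyl β-keto ester and (1E,3E)-1,4-diiodobuta-1,3-diene.
Enabling feature: C1 carries both the ring CH2 (C6) and the dienyl chain and is flanked by C2H on quaternary C3. This is the imprint of carbopalladation of a terminal allene (C2=C1=C6) at its central carbon, followed by capture of the π-allyl CH2 terminus by the C5 enolate. C3 has no hydrogen, C4 can enolise only toward C5, and the C2 symmetry lets one diiodide stitch both rings.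
Forward: geraniol → Sharpless oxirane → alkynylalane opening (sets C3) → Crabbé allene → Shi oxirane → glycol cleavage, aldol, oxidation to the β-keto ester; the diiodide is made separately; then the three-component double annulation, ester removal and ketone reduction.
Stereochemistry: C3 comes from L-(+)-tartrate through the invertive oxirane opening, the side-chain oxirane from the Shi ketone, C4 from the CBS catalyst, and the tetraene geometry from the diiodide and the ring.

Key step: step 10

Remark: C5 in 15–17 and the carbinol carbon of 10 are left configurationally undefined on purpose; all epimers converge in steps 7 and 11.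

**Step 1**
Reactants: 1 geraniol
Product: 2 [(2S,3S)-3-methyl-3-(4-methylpent-3-en-1-yl)oxiran-2-yl]methanol
Conditions: Ti(OiPr)4 (5 mol%), L-(+)-diethyl tartrate (7 mol%), t-BuOOH, 4 Å sieves, CH2Cl2, −20 °C
Reagents that add atoms: tert-butyl hydroperoxide, CC(C)(C)OO
Why: Sharpless asymmetric epoxidation: the titanium tartrate binds the allylic hydroxyl, so only the 2,3-olefin reacts, and L-(+)-tartrate sets both oxirane carbons as (2S,3S).

**Step 2**
Reactants: 2 [(2S,3S)-3-methyl-3-(4-methylpent-3-en-1-yl)oxiran-2-yl]methanol; 3 ethynyltrimethylsilane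
Product: 5 (2R,3S)-3-ethynyl-3,7-dimethyloct-6-ene-1,2-diol, via silylalkyne diol 4 (not isolated)
Conditions: 3, n-BuLi, toluene, −78 → 0 °C; Me2AlCl; then 2, 0 °C → rt; Rochelle salt work-up; crude in K2CO3, MeOH, rt
Reagents that add atoms: none
Why: Hydroxyl-directed opening of a 2,3-epoxy alcohol by an alkynylalane at the fully substituted, distal oxirane carbon with inversion creates the quaternary centre as (S) while the carbinol carbon keeps its configuration; methanolysis then removes the alkynyl silyl group (protodesilylation).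

**Step 3**
Reactants: 5 (2R,3S)-3-ethynyl-3,7-dimethyloct-6-ene-1,2-diol
Product: 6 (2R,3S)-3,7-dimethyl-3-(propa-1,2-dien-1-yl)oct-6-ene-1,2-diol
Conditions: (CH2O)n, CuI (0.5 equiv), Cy2NH, 1,4-dioxane, reflux
Reagents that add atoms: paraformaldehyde (as formaldehyde), C=O
Why: Crabbé homologation (copper-mediated Mannich alkynylation, then intramolecular hydride transfer with loss of imine) turns the terminal alkyne into the terminal allene without touching the stereocentres; free hydroxyls are tolerated.

**Step 4**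
Reactants: 6 (2R,3S)-3,7-dimethyl-3-(propa-1,2-dien-1-yl)oct-6-ene-1,2-diol
Product: 7 (2R,3S)-5-[(2R)-3,3-dimethyloxiran-2-yl]-3-methyl-3-(propa-1,2-dien-1-yl)pentane-1,2-diol
Conditions: D-fructose-derived Shi ketone (0.3 equiv), Oxone, K2CO3, Bu4NHSO4, MeCN/CH2(OMe)2/aq. borate buffer (pH 10.5), 0 °C
Reagents that add atoms: Oxone (potassium peroxymonosulfate), [K+].[O-]S(=O)(=O)OO
Why: Shi epoxidation: the chiral dioxirane should take the electron-rich trisubstituted olefin well before the hindered monosubstituted allene or the alcohols, and the D-fructose-derived ketone delivers oxygen, through its spiro transition state, to the face that gives the (R)-oxirane (the same facial sense that gives (R,R)-oxiranes from trans-olefins).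

**Step 5**
Reactants: 7 (2R,3S)-5-[(2R)-3,3-dimethyloxiran-2-yl]-3-methyl-3-(propa-1,2-dien-1-yl)pentane-1,2-diol
Product: 8 (2S)-4-[(2R)-3,3-dimethyloxiran-2-yl]-2-methyl-2-(propa-1,2-dien-1-yl)butanal
Conditions: NaIO4, THF/pH 7 phosphate buffer, 0 °C → rt
Reagents that add atoms: none
Why: Periodate glycol cleavage leaves the aldehyde on a fully substituted, non-epimerisable carbon; oxirane and allene are inert to buffered periodate.

**Step 6**
Reactants: 8 (2S)-4-[(2R)-3,3-dimethyloxiran-2-yl]-2-methyl-2-(propa-1,2-dien-1-yl)butanal; 9 2-(trimethylsilyl)ethyl acetate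
Product: 10 2-(trimethylsilyl)ethyl (4S)-6-[(2R)-3,3-dimethyloxiran-2-yl]-3-hydroxy-4-methyl-4-(propa-1,2-dien-1-yl)hexanoate (both C3 epimers)
Conditions: 9, lithium diisopropylamide, THF, −78 °C; then 8; aqueous quench at −78 °C
Reagents that add atoms: none
Why: Aldol addition of a preformed lithium ester enolate to a non-enolisable aldehyde; the new carbinol centre is formed without control because step 7 removes it.

**Step 7**
Reactants: 10 2-(trimethylsilyl)ethyl (4S)-6-[(2R)-3,3-dimethyloxiran-2-yl]-3-hydroxy-4-methyl-4-(propa-1,2-dien-1-yl)hexanoate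
Product: 11 2-(trimethylsilyl)ethyl (4S)-6-[(2R)-3,3-dimethyloxiran-2-yl]-4-methyl-3-oxo-4-(propa-1,2-dien-1-yl)hexanoate
Conditions: Dess–Martin periodinane, NaHCO3, CH2Cl2, 0 °C → rt
Reagents that add atoms: none
Why: Dess–Martin oxidation under bicarbonate buffer converts the β-hydroxy ester into the β-keto ester without acid that would open the oxirane.

**Step 8**
Reactants: 12 [(E)-2-bromoethenyl]trimethylsilane (2 equiv)
Product: 13 (1E,3E)-1,4-bis(trimethylsilyl)buta-1,3-diene
Conditions: NiCl2(PPh3)2 (10 mol%), Zn dust, PPh3, Et4NI, THF, 50 °C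
Reagents that add atoms: a second molecule of 12, [(E)-2-bromoethenyl]trimethylsilane, C[Si](C)(C)/C=C/Br
Why: Nickel-catalysed reductive homocoupling of an alkenyl bromide (zerovalent nickel regenerated by zinc) joins the bromine-bearing sp2 carbons of two molecules of 12 with retention of the (E) geometry at both olefins.

**Step 9**
Reactants: 13 (1E,3E)-1,4-bis(trimethylsilyl)buta-1,3-diene
Product: 14 (1E,3E)-1,4-diiodobuta-1,3-diene
Conditions: N-iodosuccinimide (2.2 equiv), (CF3)2CHOH, 0 °C, dark
Reagents that add atoms: N-iodosuccinimide, O=C1CCC(=O)N1I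
Why: Electrophilic ipso-iododesilylation of an alkenylsilane: iodonium attack at the silicon-bearing carbon gives a β-silyl-stabilised cation that loses silicon with retention of the (E) geometry.

**Step 10**
Reactants: 11 2-(trimethylsilyl)ethyl (4S)-6-[(2R)-3,3-dimethyloxiran-2-yl]-4-methyl-3-oxo-4-(propa-1,2-dien-1-yl)hexanoate (2.1 equiv); 14 (1E,3E)-1,4-diiodobuta-1,3-diene
Product: 16 bis[2-(trimethylsilyl)ethyl] 5,5'-[(1E,3E)-buta-1,3-diene-1,4-diyl]bis{(3S)-3-[2-((2R)-3,3-dimethyloxiran-2-yl)ethyl]-3-methyl-2-oxocyclohex-4-ene-1-carboxylate} (both epimers at C1 of each ring), via iodotriene monoadduct 15 (not isolated)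
Conditions: Pd(PPh3)4 (10 mol%), K2CO3, DMF, 60 °C, argon, dark
Reagents that add atoms: none
Why: Oxidative addition of a C–I bond of 14 to zerovalent palladium gives an (E)-dienylpalladium iodide that adds syn across the terminal C=CH2 of the allene, the dienyl carbon going to the central allene carbon from the face away from the quaternary carbon, so that an anti π-allylpalladium with C3 cis to the CH2 terminus results; the enolate carbon of the β-keto ester then attacks this CH2 terminus opposite palladium, forms the C5–C6 bond and returns zerovalent palladium, which repeats the sequence at the second C–I bond in 15. The closest known reaction type is the zerovalent-palladium-catalysed coupling–cyclisation of allenes carrying a tethered malonate or β-dicarbonyl pronucleophile with aryl and alkenyl halides. Each cyclohexene closes in a 6-endo mode with the whole allyl unit (C2, C1, C6) inside the ring, since attack at the other allyl terminus would give a cyclobutanone. No lasting stereocentre is made: C5 is epimerisable and loses its ester in step 11, C3 is untouched, the ring olefin geometry is fixed by the ring, and the (E,E) linker geometry is carried over from 14 because oxidative addition and insertion retain olefin geometry. The step needs carbon over oxygen alkylation and cyclisation over β-hydride loss or direct enolate vinylation: an O-allylated enol ether would be re-ionised by zerovalent palladium, quaternary C3 leaves the allyl unit no β-hydrogen, and the ketone can enolise only toward C5.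

**Step 11**
Reactants: 16 bis[2-(trimethylsilyl)ethyl] 5,5'-[(1E,3E)-buta-1,3-diene-1,4-diyl]bis{(3S)-3-[2-((2R)-3,3-dimethyloxiran-2-yl)ethyl]-3-methyl-2-oxocyclohex-4-ene-1-carboxylate}
Product: 18 4,4'-[(1E,3E)-buta-1,3-diene-1,4-diyl]bis{(2S)-2-[2-((2R)-3,3-dimethyloxiran-2-yl)ethyl]-2-methylcyclohex-3-en-1-one}, via bis(β-keto acid) 17 (not isolated)
Conditions: tetrabutylammonium fluoride, THF, 0 → 40 °C; pH 7 buffer work-up; dark
Reagents that add atoms: none
Why: Fluoride-induced fragmentation of the 2-(trimethylsilyl)ethyl esters gives β-keto carboxylates that decarboxylate on gentle warming, which removes the activating groups without acid or strong heat that would endanger the oxiranes or the tetraene.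

**Step 12**
Reactants: 18 4,4'-[(1E,3E)-buta-1,3-diene-1,4-diyl]bis{(2S)-2-[2-((2R)-3,3-dimethyloxiran-2-yl)ethyl]-2-methylcyclohex-3-en-1-one}
Product: 19 4,4'-[(1E,3E)-buta-1,3-diene-1,4-diyl]bis{(1S,2S)-2-[2-((2R)-3,3-dimethyloxiran-2-yl)ethyl]-2-methylcyclohex-3-en-1-ol} (target)
Conditions: (R)-2-methyl-CBS-oxazaborolidine (0.5 equiv per ketone), catecholborane, toluene, −40 → −20 °C; MeOH quench, pH 7 buffer; dark
Reagents that add atoms: none
Why: Corey–Bakshi–Shibata reduction: the ketone has no useful intrinsic facial bias (methyl versus CH2 on the neighbouring quaternary carbon), so the (R)-oxazaborolidine decides, binding the carbonyl with quaternary C3 as the large group and delivering hydride to give the (S)-carbinol in both rings, as it gives (S)-1-phenylethanol from acetophenone.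

**Compound list**

1 | geraniol, (2E)-3,7-dimethylocta-2,6-dien-1-ol | CC(C)=CCC/C(C)=C/CO | starting material
2 | [(2S,3S)-3-methyl-3-(4-methylpent-3-en-1-yl)oxiran-2-yl]methanol | OC[C@@H]1O[C@@]1(C)CCC=C(C)C | intermediate
3 | ethynyltrimethylsilane | C#C[Si](C)(C)C | starting material
4 | (2R,3S)-3,7-dimethyl-3-[(trimethylsilyl)ethynyl]oct-6-ene-1,2-diol | C[Si](C)(C)C#C[C@](C)(CCC=C(C)C)[C@@H](O)CO | intermediate
5 | (2R,3S)-3-ethynyl-3,7-dimethyloct-6-ene-1,2-diol | C#C[C@](C)(CCC=C(C)C)[C@@H](O)CO | intermediate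
6 | (2R,3S)-3,7-dimethyl-3-(propa-1,2-dien-1-yl)oct-6-ene-1,2-diol | C=C=C[C@](C)(CCC=C(C)C)[C@@H](O)CO | intermediate
7 | (2R,3S)-5-[(2R)-3,3-dimethyloxiran-2-yl]-3-methyl-3-(propa-1,2-dien-1-yl)pentane-1,2-diol | C=C=C[C@](C)(CC[C@H]1OC1(C)C)[C@@H](O)CO | intermediate
8 | (2S)-4-[(2R)-3,3-dimethyloxiran-2-yl]-2-methyl-2-(propa-1,2-dien-1-yl)butanal | C=C=C[C@](C)(CC[C@H]1OC1(C)C)C=O | intermediate
9 | 2-(trimethylsilyl)ethyl acetate | CC(=O)OCC[Si](C)(C)C | starting material
10 | 2-(trimethylsilyl)ethyl (4S)-6-[(2R)-3,3-dimethyloxiran-2-yl]-3-hydroxy-4-methyl-4-(propa-1,2-dien-1-yl)hexanoate | C=C=C[C@](C)(CC[C@H]1OC1(C)C)C(O)CC(=O)OCC[Si](C)(C)C | intermediate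
11 | 2-(trimethylsilyl)ethyl (4S)-6-[(2R)-3,3-dimethyloxiran-2-yl]-4-methyl-3-oxo-4-(propa-1,2-dien-1-yl)hexanoate | C=C=C[C@](C)(CC[C@H]1OC1(C)C)C(=O)CC(=O)OCC[Si](C)(C)C | intermediate
12 | [(E)-2-bromoethenyl]trimethylsilane | C[Si](C)(C)/C=C/Br | starting material
13 | (1E,3E)-1,4-bis(trimethylsilyl)buta-1,3-diene | C[Si](C)(C)/C=C/C=C/[Si](C)(C)C | intermediate
14 | (1E,3E)-1,4-diiodobuta-1,3-diene | I/C=C/C=C/I | intermediate
15 | 2-(trimethylsilyl)ethyl (3S)-3-[2-((2R)-3,3-dimethyloxiran-2-yl)ethyl]-5-[(1E,3E)-4-iodobuta-1,3-dien-1-yl]-3-methyl-2-oxocyclohex-4-ene-1-carboxylate | I/C=C/C=C/C1=C[C@](C)(CC[C@H]2OC2(C)C)C(=O)C(C(=O)OCC[Si](C)(C)C)C1 | intermediate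
16 | bis[2-(trimethylsilyl)ethyl] 5,5'-[(1E,3E)-buta-1,3-diene-1,4-diyl]bis{(3S)-3-[2-((2R)-3,3-dimethyloxiran-2-yl)ethyl]-3-methyl-2-oxocyclohex-4-ene-1-carboxylate} | CC1(C)O[C@@H]1CC[C@@]1(C)C=C(/C=C/C=C/C2=C[C@](C)(CC[C@H]3OC3(C)C)C(=O)C(C(=O)OCC[Si](C)(C)C)C2)CC(C(=O)OCC[Si](C)(C)C)C1=O | intermediate
17 | 5,5'-[(1E,3E)-buta-1,3-diene-1,4-diyl]bis{(3S)-3-[2-((2R)-3,3-dimethyloxiran-2-yl)ethyl]-3-methyl-2-oxocyclohex-4-ene-1-carboxylic acid} | CC1(C)O[C@@H]1CC[C@@]1(C)C=C(/C=C/C=C/C2=C[C@](C)(CC[C@H]3OC3(C)C)C(=O)C(C(O)=O)C2)CC(C(O)=O)C1=O | intermediate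
18 | 4,4'-[(1E,3E)-buta-1,3-diene-1,4-diyl]bis{(2S)-2-[2-((2R)-3,3-dimethyloxiran-2-yl)ethyl]-2-methylcyclohex-3-en-1-one} | CC1(C)O[C@@H]1CC[C@@]1(C)C=C(/C=C/C=C/C2=C[C@](C)(CC[C@H]3OC3(C)C)C(=O)CC2)CCC1=O | intermediate
19 | 4,4'-[(1E,3E)-buta-1,3-diene-1,4-diyl]bis{(1S,2S)-2-[2-((2R)-3,3-dimethyloxiran-2-yl)ethyl]-2-methylcyclohex-3-en-1-ol} | CC1(C)O[C@@H]1CC[C@@]1(C)C=C(/C=C/C=C/C2=C[C@](C)(CC[C@H]3OC3(C)C)[C@@H](O)CC2)CC[C@@H]1O | target

**Count**

Total steps: 12 (steps 1–7 and 10–12 in the main line, steps 8–9 for the linker).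
Longest linear sequence: 10 steps (1–7, 10, 11, 12).

**Steps most likely to fail**

Step 10. After the first annulation the second C–I bond sits in a light- and base-sensitive iodotriene, and its oxidative addition must outrun oligomerisation. At either end the π-allyl intermediate could also equilibrate to the syn form, which cannot close the six-membered ring, or the enolate could be vinylated directly. Fallback: ring formation and dimerisation are separated. Setting out from 11, the same zerovalent-palladium annulation is run with the commercial (E)-2-bromovinylboronic acid MIDA ester as the only, monofunctional halide, which should give 2-(trimethylsilyl)ethyl (3S)-3-[2-((2R)-3,3-dimethyloxiran-2-yl)ethyl]-3-methyl-5-[(E)-2-(6-methyl-4,8-dioxo-1,3,6,2-dioxazaborocan-2-yl)ethenyl]-2-oxocyclohex-4-ene-1-carboxylate F1 as a bench-stable alkenyl boronate. Two molecules of F1 are then joined at their boron-bearing carbons by Pd(OAc)2-catalysed oxidative homocoupling, run in THF at rt with aqueous K3PO4 for slow release of the boronic acid and with O2 or 1,4-benzoquinone as the oxidant, with retention of the (E) geometry. This comes back to the route at 16.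

Step 12. Two hindered ketones next to quaternary carbons must be reduced under full catalyst control. A slow catalysed reduction would let uncatalysed borane reduction erode the facial selectivity, and boron species may attack the oxiranes. Fallback: setting out from 18, the reduction is handed to a ketoreductase (NADPH-dependent, glucose/glucose dehydrogenase recycling, buffer with a water-miscible cosolvent) chosen by screening for (S)-selective delivery of hydride. This comes back to the route directly at 19 and makes no new isolated compound.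

Step 2. The alane may transfer the alkynyl group to the secondary oxirane carbon, or its Lewis acidity may trigger hydride or alkyl shifts of the trisubstituted oxirane instead of clean invertive attack at the tertiary carbon. Fallback: the quaternary centre is built by a stereospecific 1,2-shift instead. Setting out from 1, Sharpless epoxidation with D-(−)-diethyl tartrate gives [(2R,3R)-3-methyl-3-(4-methylpent-3-en-1-yl)oxiran-2-yl]methanol F2 as the mirror image of 2. Silylation with t-BuMe2SiCl and imidazole gives tert-butyldimethyl{[(2R,3R)-3-methyl-3-(4-methylpent-3-en-1-yl)oxiran-2-yl]methoxy}silane F3 as the substrate for the rearrangement. Methylaluminium bis(4-bromo-2,6-di-tert-butylphenoxide) in CH2Cl2 at −78 °C then moves the siloxymethyl group anti onto the tertiary oxirane carbon, with inversion, and gives (2R)-2-{[(tert-butyldimethylsilyl)oxy]methyl}-2,6-dimethylhept-5-enal F4 with the quaternary centre in place. Ohira–Bestmann homologation gives tert-butyl{[(2S)-2-ethynyl-2,6-dimethylhept-5-en-1-yl]oxy}dimethylsilane F5 without touching that centre. Crabbé homologation gives tert-butyl{[(2S)-2,6-dimethyl-2-(propa-1,2-dien-1-yl)hept-5-en-1-yl]oxy}dimethylsilane F6 as the terminal allene. Shi epoxidation with the D-fructose-derived ketone gives tert-butyl({(2S)-4-[(2R)-3,3-dimethyloxiran-2-yl]-2-methyl-2-(propa-1,2-dien-1-yl)butyl}oxy)dimethylsilane F7 with the (R)-oxirane. Tetrabutylammonium fluoride gives (2S)-4-[(2R)-3,3-dimethyloxiran-2-yl]-2-methyl-2-(propa-1,2-dien-1-yl)butan-1-ol F8 as the free primary alcohol. Buffered Dess–Martin oxidation of F8 then comes back to the route at 8.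

**Further compounds**

F1 | step 10 | 2-(trimethylsilyl)ethyl (3S)-3-[2-((2R)-3,3-dimethyloxiran-2-yl)ethyl]-3-methyl-5-[(E)-2-(6-methyl-4,8-dioxo-1,3,6,2-dioxazaborocan-2-yl)ethenyl]-2-oxocyclohex-4-ene-1-carboxylate | C[N+]12CC(=O)O[B-]1(/C=C/C3=C[C@](C)(CC[C@H]4OC4(C)C)C(=O)C(C(=O)OCC[Si](C)(C)C)C3)OC(=O)C2
F0 | step 12 | none | none
F2 | step 2 | [(2R,3R)-3-methyl-3-(4-methylpent-3-en-1-yl)oxiran-2-yl]methanol | OC[C@H]1O[C@]1(C)CCC=C(C)C
F3 | step 2 | tert-butyldimethyl{[(2R,3R)-3-methyl-3-(4-methylpent-3-en-1-yl)oxiran-2-yl]methoxy}silane | CC(C)(C)[Si](C)(C)OC[C@H]1O[C@]1(C)CCC=C(C)C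
F4 | step 2 | (2R)-2-{[(tert-butyldimethylsilyl)oxy]methyl}-2,6-dimethylhept-5-enal | O=C[C@](C)(CCC=C(C)C)CO[Si](C)(C)C(C)(C)C
F5 | step 2 | tert-butyl{[(2S)-2-ethynyl-2,6-dimethylhept-5-en-1-yl]oxy}dimethylsilane | C#C[C@](C)(CCC=C(C)C)CO[Si](C)(C)C(C)(C)C
F6 | step 2 | tert-butyl{[(2S)-2,6-dimethyl-2-(propa-1,2-dien-1-yl)hept-5-en-1-yl]oxy}dimethylsilane | C=C=C[C@](C)(CCC=C(C)C)CO[Si](C)(C)C(C)(C)C
F7 | step 2 | tert-butyl({(2S)-4-[(2R)-3,3-dimethyloxiran-2-yl]-2-methyl-2-(propa-1,2-dien-1-yl)butyl}oxy)dimethylsilane | C=C=C[C@](C)(CC[C@H]1OC1(C)C)CO[Si](C)(C)C(C)(C)C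
F8 | step 2 | (2S)-4-[(2R)-3,3-dimethyloxiran-2-yl]-2-methyl-2-(propa-1,2-dien-1-yl)butan-1-ol | C=C=C[C@](C)(CC[C@H]1OC1(C)C)CO
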